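# Proposed synthesis of (3R,4R)-4-(4-hydroxy-3-methoxybenzoyl)-3-(4-hydroxy-3-methoxybenzyl)dihydrofuran-2(3H)-one (15)

## The problem

Compound 15 is a monocyclic γ-butyrolactone (O1, carbonyl C2, C3, C4, C5) carrying a guaiacylmethyl group on C3 and a guaiacyl ketone on C4. No rings are fused, so the work lies in the chain C2–C3–C4–ketone carbon and its two adjacent stereocentres, both R, with the substituents trans. The two centres differ in character. C4 is α to the aryl ketone and can be equilibrated, so it can be made to follow C3 into the more stable trans arrangement. C3 is α only to the lactone carbonyl, cannot be corrected without endangering optical purity, and must be set absolutely; control therefore runs from C3 to C4 and not in reverse.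

Several groups will not survive rough treatment. The free guaiacol hydroxyls are oxidation-prone and must be masked. The C5–O1 bond is β to the ketone, so a strong base can expel the carboxylate by E1cB. The electron-rich aryl ketone can be over-reduced under hydrogenation. The two dialkoxyarenes limit the choice of oxidants.

The enabling feature is that the ketone carbon and C2 stand 1,4 to each other across the C3–C4 bond. Joined end to end they become the two sp2 carbons of a 1-arylcyclobutene whose sp3 carbons are C3 and C4. Oxidative cleavage of that double bond returns both carbonyl carbons at once. Such a cyclobutene is the (2+2) adduct of an arylalkyne (ketone carbon and C2) and a 4-arylbut-2-enoyl unit (C3, C4 and, as its acyl carbon, C5), and both halves derive from the same guaiacyl feedstocks, vanillin and eugenol.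

## Retrosynthesis

**15 to 14.** The two phenolic O–H bonds are traced back to O–benzyl bonds in the trans keto lactone 14. Benzyl ethers are preferred to silyl or acyl groups for three reasons. They survive carbonate in methanol, a titanium Lewis acid, LiBH4, ozone at low temperature and DBU. They keep the alkyne-derived arene electron-rich, which the key step needs and an acyl group would not allow. They leave without base or fluoride, which would threaten the β-acyloxy ketone. The forward reaction must cleave two benzyl ethers faster than it reduces the ketone.

**14 to 13.** No skeletal bond is cut; only the C4–H bond is exchanged, so that trans 14 comes from its cis C4 epimer 13. The cut is dictated by what the cyclobutene delivers (next paragraph). It is placed at the lactone stage and not at the lactol stage because in lactol 12 the C3 centre is α to a masked aldehyde and the open form is a β-hydroxy ketone that can undergo retro-aldol loss of formaldehyde. In 13, C3 is the least acidic position. The forward step needs a base that enolises the ketone only.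

**13 to 12 to 9.** The lactone carbonyl of 13 is stepped down to lactol 12. Its O1–C2 bond is opened to the hydroxy keto aldehyde 11, and the two carbonyl carbons are reconnected as a C=C bond through the primary ozonide 10, giving the cyclobutenylmethanol 9. The four-membered ring is the only carbocycle that contains exactly C2, C3, C4 and the ketone carbon, so this reconnection removes both carbonyls and leaves a hydrocarbon ring with one hydroxymethyl group.

The mapping is: cyclobutene C1 (CH2OH-bearing) is lactone C4; cyclobutene C2 (aryl-bearing) is the ketone carbon; cyclobutene C3 (=CH) is lactone C2; cyclobutene C4 (benzyl-bearing) is lactone C3. At lactone C4 the ring member and the exocyclic substituent change roles on cleavage, so the trans cyclobutene 9 gives the cis lactone series. The forward reaction must cleave a strained styrenyl double bond without touching two dialkoxyarenes.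

**9 to 8.** The primary alcohol is traced to the N-acyl oxazolidinone 8, with C5 at the acyl oxidation level. The imide is kept until after the cycloaddition because it gives the two-point binding that a chiral Lewis acid needs. It is reduced before the alkene is cleaved so that the hydroxyl is in place to trap the aldehyde. The forward reduction must attack the exocyclic carbonyl and leave the allylic, imide-activated C1–H untouched.

**8 to 4 and 7.** Both ring bonds that flank the sp3 carbons are cut: cyclobutene C3–C4 (lactone C2–C3) and cyclobutene C1–C2 (lactone C4–ketone carbon). This divides 8 into the enoyl imide 4 and the arylalkyne 7, two fragments of equal size. The cut is polarity-matched: the nucleophilic alkyne CH meets the electrophilic β-carbon of the imide, and the aryl-stabilised cationic carbon meets the enolate carbon. The other pairing of ring bonds would require an unpolarised alkene–alkyne union. The forward step must deliver one regioisomer, one enantioface at butenoyl C3 and the trans relationship.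

**4 to 2 and 3; 2 to 1.** The C2=C3 double bond of the butenoyl chain is cut by cross-metathesis logic into O-benzyleugenol 2 and commercial 3-acryloyl-1,3-oxazolidin-2-one 3. This avoids the arylacetaldehyde that a carbonyl olefination would need. Compound 2 is the benzyl ether of eugenol 1. The forward metathesis must give the E alkene without moving the double bond into conjugation with the arene.

**7 to 6 to 5.** The alkyne carbon is removed by one-carbon homologation logic to O-benzylvanillin 6, the benzyl ether of vanillin 5. This route to the arylalkyne needs no aryl halide and no palladium.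

## Roads not taken

**Alternative 1:** The lactone is cut at the C2–C3 bond. The precursor is the Se-phenyl selenocarbonate A1 of a homoallylic alcohol that already carries C4 and a silyl-protected benzylic carbinol in place of the ketone. A silane chain carrier with an azo initiator would generate the alkoxycarbonyl radical, which adds 5-exo to the styrene and gives the trans lactone A2. Desilylation, oxidation of the carbinol and debenzylation would follow.

- Merits: the ring closure is a well-precedented radical reaction, tolerant of the arenes. In A2 only C3 is acidic, so any cis isomer could be equilibrated to trans with no risk to C4. In security of the key step this road is better than the chosen plan.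
- Weak points: the closure creates no absolute stereochemistry. A1 needs C4 and the carbinol centre set beforehand by a separate asymmetric C–C bond formation, and the carbinol centre is then destroyed by oxidation. The styrene, the protected aldol-type array and the selenocarbonate make the route to A1 long.
- Comparison: the chosen plan offers a shorter, convergent assembly from two feedstock phenols in which both C–C bonds and the absolute configuration arise in one catalytic step. It pays for this with a key step that is not yet precedented.

**Alternative 2:** The bonds from the ketone carbon to C4 and to the arene are cut. A zerovalent palladium catalyst would join the 3-benzyltetronic acid triflate A3, the arylboronic acid A4 and carbon monoxide A5 to the achiral butenolide A6.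

- Merits: high convergence, a flat and probably crystalline intermediate, and very few steps to the full carbon skeleton. In step count to the skeleton this road is better.
- Weak points: direct coupling without carbon monoxide uptake competes on an electron-poor vinyl triflate. More seriously, both stereocentres are deferred to an enantioselective reduction of a tetrasubstituted alkene that is conjugated to a lactone and a ketone and sits beside two benzyl ethers. No reliable method exists for this. Syn addition of hydrogen would give the cis isomer; this could be repaired at C4, but the absolute configuration at C3 would rest entirely on the unprecedented reduction.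
- Comparison: the chosen plan sets C3 in the bond-forming event itself under a defined ligand model and leaves only the correctable C4 centre for later.

**Alternative 3:** Three bonds are cut at once: benzylic CH2–C3, C4–C5 and O1–C2. A monovalent copper catalyst with a chiral phosphoramidite would transfer the benzyl group of the benzylzinc bromide A8 to the aroylacrylate A7 at the carbon α to the ester. The ketone enolate would add to formaldehyde A9, and the alkoxide would close the lactone to give A10, which is identical with 14 of the chosen route.

- Merits: this is the most step-economic road. It would reach the penultimate compound in one operation, needs no redox adjustment, and would save about five steps.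
- Weak points: three events must succeed in one flask. Enantioselective copper-catalysed transfer of a benzylic group from a zinc halide is poorly developed. The zinc enolate must be trapped by monomeric formaldehyde without double hydroxymethylation, retro-aldol or dehydration to the methylene ketone. The trans relationship would rest on equilibration under conditions where the β-acyloxy ketone is already present.
- Comparison: the chosen plan concentrates its risk in one two-component step with a clear polar mechanism and follows it with conventional reactions. Both plans contain one step beyond precedent.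

Key step: step 5

Assumption: the titanium TADDOLate is taken to shield the same face of the chelated s-cis enoyl imide as in its cycloadditions with dienes, where the (R,R) ligand leaves the C2-Re/C3-Si face open. The (S,S) ligand is therefore specified, and the (R,R) ligand would be used if the sense of induction proved reversed.

## Route

Step 1
Reactants: 1 eugenol (4-allyl-2-methoxyphenol)
Product: 2 4-allyl-1-(benzyloxy)-2-methoxybenzene
Conditions: BnBr, K2CO3, DMF, rt
Reagents that add atoms: benzyl bromide, BrCc1ccccc1
Why: Williamson ether synthesis; the phenoxide displaces bromide from benzyl bromide and the allyl group is inert to carbonate.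

Step 2
Reactants: 2 4-allyl-1-(benzyloxy)-2-methoxybenzene; 3 3-acryloyl-1,3-oxazolidin-2-one
Product: 4 3-[(E)-4-(4-benzyloxy-3-methoxyphenyl)but-2-enoyl]-1,3-oxazolidin-2-one
Conditions: second-generation Grubbs catalyst (5 mol%), 1,4-benzoquinone (10 mol%), CH2Cl2, 40 °C
Reagents that add atoms: none
Why: Olefin cross-metathesis between a reactive terminal allylarene and an electron-poor acryloyl imide that homodimerises slowly should favour the cross product, with the E alkene formed under thermodynamic control. Benzoquinone is added to suppress ruthenium hydride-induced double-bond migration.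

Step 3
Reactants: 5 vanillin (4-hydroxy-3-methoxybenzaldehyde)
Product: 6 4-(benzyloxy)-3-methoxybenzaldehyde
Conditions: BnBr, K2CO3, DMF, rt
Reagents that add atoms: benzyl bromide, BrCc1ccccc1
Why: Williamson ether synthesis on the phenoxide; the non-enolisable aldehyde is unaffected.

Step 4
Reactants: 6 4-(benzyloxy)-3-methoxybenzaldehyde
Product: 7 1-(benzyloxy)-4-ethynyl-2-methoxybenzene
Conditions: dimethyl (1-diazo-2-oxopropyl)phosphonate, K2CO3, MeOH, rt
Reagents that add atoms: dimethyl (1-diazo-2-oxopropyl)phosphonate, COP(=O)(OC)C(=[N+]=[N-])C(C)=O
Why: Seyferth–Gilbert homologation in the Ohira–Bestmann modification; methanolysis releases the diazomethylphosphonate anion, which olefinates the aldehyde, and loss of dinitrogen with a 1,2-hydrogen shift gives the terminal alkyne. A non-enolisable aryl aldehyde is the standard substrate.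

Step 5
Reactants: 4 3-[(E)-4-(4-benzyloxy-3-methoxyphenyl)but-2-enoyl]-1,3-oxazolidin-2-one; 7 1-(benzyloxy)-4-ethynyl-2-methoxybenzene
Product: 8 3-{[(1R,4S)-4-(4-benzyloxy-3-methoxybenzyl)-2-(4-benzyloxy-3-methoxyphenyl)cyclobut-2-en-1-yl]carbonyl}-1,3-oxazolidin-2-one (trans)
Conditions: TiCl2(OiPr)2 (20 mol%), (S,S)-TADDOL [(4S,5S)-2,2-dimethyl-α,α,α′,α′-tetraphenyl-1,3-dioxolane-4,5-dimethanol] (22 mol%), 4 Å molecular sieves, 7 (2 equiv), toluene, −20 to 0 °C
Reagents that add atoms: none
Why: Proposed new method: the TADDOLate-bound TiCl2 fragment (tetravalent titanium) chelates both imide carbonyls of 4 in the s-cis form, the terminal carbon of 7 attacks butenoyl C3, positive charge develops on the aryl-bearing alkyne carbon where the para-benzyloxy group stabilises it, and the titanium enolate carbon (butenoyl C2) then collapses onto this vinyl cation. The closest known reaction types are the Lewis acid-catalysed (2+2) cycloaddition of arylalkynes with acrylates and the chiral titanium–TADDOL-catalysed (2+2) cycloaddition of alkynyl sulfides with enoyl oxazolidinones; a β-alkyl acceptor combined with a simple arylalkyne under enantiocontrol is covered by neither. The cyclobutene closes by 4-exo attack of the enolate carbon on the digonal cationic carbon, the enolate double bond remaining outside the new ring. The stereocentre at cyclobutene C4 (future lactone C3) is set by the ligand, whose aryl groups are expected to block the C2-Re/C3-Si face of the bound imide so that the alkyne enters on the Re face of butenoyl C3. The centre at cyclobutene C1 follows from the E geometry of 4, because collapse of the short-lived zwitterion should be faster than bond rotation and the trans cyclobutene is also the more stable isomer. Regioselectivity is secured by polarity: the nucleophilic CH terminus goes to the electrophilic C3 and the cation sits on the carbon that carries the donor arene. Chemoselectivity is secured by using 7 in excess at low temperature, so that the electron-rich styrene unit of 8 does not compete for activated 4.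

Step 6
Reactants: 8 trans cyclobutenyl imide
Product: 9 [(1R,4S)-4-(4-benzyloxy-3-methoxybenzyl)-2-(4-benzyloxy-3-methoxyphenyl)cyclobut-2-en-1-yl]methanol
Conditions: LiBH4, MeOH (1 equiv), THF, 0 °C
Reagents that add atoms: none
Why: Reductive cleavage of an N-acyl oxazolidinone; hydride attacks the lithium-chelated exocyclic carbonyl and the released aldehyde is reduced further. The reagent is not basic enough to disturb the stereocentres or the styrenyl double bond.

Step 7
Reactants: 9 cyclobutenylmethanol
Product: 12 (3R,4S)-4-(4-benzyloxy-3-methoxybenzoyl)-3-(4-benzyloxy-3-methoxybenzyl)tetrahydrofuran-2-ol (cis keto lactol; anomeric mixture), via primary ozonide 10 (not isolated), via hydroxy keto aldehyde 11 (not isolated)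
Conditions: O3, CH2Cl2/MeOH (4:1), −78 °C, Sudan Red 7B end-point; then Me2S, −78 °C to rt
Reagents that add atoms: ozone, [O-][O+]=O
Why: Ozonolysis with reductive work-up; the strained, electron-rich styrenyl double bond adds ozone far faster than the arenes, giving 10, and reduction of its cleavage products gives keto aldehyde 11. The primary alcohol then adds to the aldehyde (5-exo-trig) to form the five-membered lactol; C3 and C4 are not touched, so the trans cyclobutene gives the cis lactol.

Step 8
Reactants: 12 cis keto lactol
Product: 13 (3R,4S)-4-(4-benzyloxy-3-methoxybenzoyl)-3-(4-benzyloxy-3-methoxybenzyl)dihydrofuran-2(3H)-one (cis keto lactone)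
Conditions: TEMPO (20 mol%), PhI(OAc)2, CH2Cl2, rt
Reagents that add atoms: none
Why: Oxoammonium-mediated oxidation of a lactol to the lactone under near-neutral conditions. It removes the latent aldehyde next to C3 before any base is applied.

Step 9
Reactants: 13 cis keto lactone
Product: 14 (3R,4R)-4-(4-benzyloxy-3-methoxybenzoyl)-3-(4-benzyloxy-3-methoxybenzyl)dihydrofuran-2(3H)-one (trans keto lactone)
Conditions: DBU (0.5 equiv), CH2Cl2, rt
Reagents that add atoms: none
Why: Base-mediated epimerisation α to a ketone through the enolate; C4 is equilibrated under the control of C3 to the more stable trans lactone, which sets the (4R) centre. The C3–H, α only to the lactone carbonyl, is markedly less acidic and should not be enolised by an amidine base, and expulsion of the ring carboxylate from the exocyclic enolate is stereoelectronically poor because the C5–O1 bond lies near the nodal plane of the enolate.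

Step 10
Reactants: 14 trans keto lactone bis(benzyl ether)
Product: 15 (3R,4R)-4-(4-hydroxy-3-methoxybenzoyl)-3-(4-hydroxy-3-methoxybenzyl)dihydrofuran-2(3H)-one
Conditions: H2 (1 atm), Pd/C (10%), EtOAc, rt
Reagents that add atoms: none
Why: Catalytic hydrogenolysis of aryl benzyl ethers; under neutral conditions it should be faster than reduction of the donor-substituted aryl ketone if hydrogen uptake is stopped after two equivalents. No stereocentre is involved.

## Compound list

1 | eugenol (4-allyl-2-methoxyphenol) | COc1cc(CC=C)ccc1O | starting material
2 | 4-allyl-1-(benzyloxy)-2-methoxybenzene | C=CCc1ccc(OCc2ccccc2)c(OC)c1 | intermediate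
3 | 3-acryloyl-1,3-oxazolidin-2-one | C=CC(=O)N1CCOC1=O | starting material
4 | 3-[(E)-4-(4-benzyloxy-3-methoxyphenyl)but-2-enoyl]-1,3-oxazolidin-2-one | O=C(/C=C/Cc1ccc(OCc2ccccc2)c(OC)c1)N1CCOC1=O | intermediate
5 | vanillin (4-hydroxy-3-methoxybenzaldehyde) | COc1cc(C=O)ccc1O | starting material
6 | 4-(benzyloxy)-3-methoxybenzaldehyde | O=Cc1ccc(OCc2ccccc2)c(OC)c1 | intermediate
7 | 1-(benzyloxy)-4-ethynyl-2-methoxybenzene | COc1cc(C#C)ccc1OCc1ccccc1 | intermediate
8 | 3-{[(1R,4S)-4-(4-benzyloxy-3-methoxybenzyl)-2-(4-benzyloxy-3-methoxyphenyl)cyclobut-2-en-1-yl]carbonyl}-1,3-oxazolidin-2-one (trans) | O=C([C@@H]1[C@@H](Cc2ccc(OCc3ccccc3)c(OC)c2)C=C1c1ccc(OCc2ccccc2)c(OC)c1)N1CCOC1=O | intermediate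
9 | [(1R,4S)-4-(4-benzyloxy-3-methoxybenzyl)-2-(4-benzyloxy-3-methoxyphenyl)cyclobut-2-en-1-yl]methanol | OC[C@@H]1[C@@H](Cc2ccc(OCc3ccccc3)c(OC)c2)C=C1c1ccc(OCc2ccccc2)c(OC)c1 | intermediate
10 | primary ozonide of 9 (1,2,3-trioxolane cis-fused across the former double bond, either face; not isolated) | OC[C@@H]1[C@@H](Cc2ccc(OCc3ccccc3)c(OC)c2)C2OOOC12c1ccc(OCc2ccccc2)c(OC)c1 | intermediate
11 | (2R,3S)-3-(4-benzyloxy-3-methoxybenzoyl)-2-(4-benzyloxy-3-methoxybenzyl)-4-hydroxybutanal (not isolated) | OC[C@H]([C@@H](Cc1ccc(OCc2ccccc2)c(OC)c1)C=O)C(=O)c1ccc(OCc2ccccc2)c(OC)c1 | intermediate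
12 | (3R,4S)-4-(4-benzyloxy-3-methoxybenzoyl)-3-(4-benzyloxy-3-methoxybenzyl)tetrahydrofuran-2-ol (cis; anomeric mixture) | COc1cc(C[C@H]2C(O)OC[C@H]2C(=O)c2ccc(OCc3ccccc3)c(OC)c2)ccc1OCc1ccccc1 | intermediate
13 | (3R,4S)-4-(4-benzyloxy-3-methoxybenzoyl)-3-(4-benzyloxy-3-methoxybenzyl)dihydrofuran-2(3H)-one (cis) | COc1cc(C[C@H]2C(=O)OC[C@H]2C(=O)c2ccc(OCc3ccccc3)c(OC)c2)ccc1OCc1ccccc1 | intermediate
14 | (3R,4R)-4-(4-benzyloxy-3-methoxybenzoyl)-3-(4-benzyloxy-3-methoxybenzyl)dihydrofuran-2(3H)-one (trans) | COc1cc(C[C@H]2C(=O)OC[C@@H]2C(=O)c2ccc(OCc3ccccc3)c(OC)c2)ccc1OCc1ccccc1 | intermediate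
15 | (3R,4R)-4-(4-hydroxy-3-methoxybenzoyl)-3-(4-hydroxy-3-methoxybenzyl)dihydrofuran-2(3H)-one | COc1cc(C[C@H]2C(=O)OC[C@@H]2C(=O)c2ccc(O)c(OC)c2)ccc1O | target

## Step count and risk

Total: 10 steps. Longest linear sequence: 8 steps (steps 1, 2, 5, 6, 7, 8, 9, 10 from eugenol; equally steps 3, 4, 5 to 10 from vanillin).

**Step 5 (key step, proposed new method).** The most likely failure is insufficient reactivity. A β-alkyl enoyl imide bound to a mild titanium TADDOLate may be too weak an electrophile for an arylalkyne, so that Lewis-acid-induced oligomerisation of 7, chloride capture of the vinyl cation, or migration of the double bond of 4 into conjugation with its arene outruns ring closure. The second risk is poor facial selectivity, because the ligand model is extrapolated from other reaction partners. Raising the promoter to a full equivalent would be tried first.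

The fallback uses known chemistry; it sets out from 6 and returns to the route at 14. One portion of 6 would be converted with propane-1,3-dithiol and BF3·OEt2 into 2-(4-benzyloxy-3-methoxyphenyl)-1,3-dithiane F1. A second portion would be reduced with NaBH4 to (4-benzyloxy-3-methoxyphenyl)methanol F2 and brominated with PBr3 to 4-benzyloxy-3-methoxybenzyl bromide F3. Lithiated F1 (n-BuLi, THF, −78 °C) would add to commercial (5R)-5-(l-menthyloxy)furan-2(5H)-one anti to the menthyloxy group, and the lactone enolate would be alkylated by F3 anti to the new substituent. This tandem conjugate addition–alkylation should give (3R,4R,5R)-3-(4-benzyloxy-3-methoxybenzyl)-4-[2-(4-benzyloxy-3-methoxyphenyl)-1,3-dithian-2-yl]-5-(l-menthyloxy)dihydrofuran-2(3H)-one F4. NaBH4/KOH in aqueous ethanol followed by acidification opens the acetal lactone, reduces the freed aldehyde and relactonises with loss of menthol. The product is (3R,4R)-3-(4-benzyloxy-3-methoxybenzyl)-4-[2-(4-benzyloxy-3-methoxyphenyl)-1,3-dithian-2-yl]dihydrofuran-2(3H)-one F5. Dithiane hydrolysis with HgO and BF3·OEt2 in aqueous THF would give 14, which continues with step 10.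

**Step 2.** The likely failure is migration of the allyl double bond of 2 into conjugation with the arene by ruthenium hydride species. This would lead to a chain-shortened cinnamoyl imide or to the but-3-enoyl isomer of 4. Turnover may also be slow because the imide can chelate the ruthenium carbene. The fallback sets out from 2 and returns at 4. Ozonolysis of 2 (O3, CH2Cl2/MeOH, −78 °C, then Me2S) would give (4-benzyloxy-3-methoxyphenyl)acetaldehyde F6. An E-selective Wittig reaction with the stabilised ylide 3-[(triphenyl-λ5-phosphanylidene)acetyl]-1,3-oxazolidin-2-one in CH2Cl2 at room temperature would then give 4 without a metathesis catalyst.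

**Step 7.** The likely failure is over-oxidation: attack of ozone on the dialkoxyarenes or on the benzylic C–H bonds of the benzyl ethers once the alkene is consumed. The fallback sets out from 9 and returns at 12. Dihydroxylation with catalytic OsO4 and NMO in acetone/water would give 3-(4-benzyloxy-3-methoxybenzyl)-1-(4-benzyloxy-3-methoxyphenyl)-4-(hydroxymethyl)cyclobutane-1,2-diol F7, as a mixture of facial isomers that converge. Glycol cleavage with NaIO4 in THF/water would give 11, which closes to 12.

**Step 9.** The likely failure is erosion of enantiopurity by competing enolisation at C3; together with equilibration at C4 this leads to the enantiomer of 14. Base-induced opening of the lactone by loss of the carboxylate from the C4 enolate is the second risk. The fallback sets out from 12 and returns at 14. Treatment of 12 with MeOH and PPTS would give the cis keto methyl acetal (3R,4S)-4-(4-benzyloxy-3-methoxybenzoyl)-3-(4-benzyloxy-3-methoxybenzyl)-2-methoxytetrahydrofuran F8. In F8, C3 is flanked by an acetal carbon and cannot enolise, and no carboxylate leaving group exists. NaOMe in MeOH would equilibrate C4 to the trans keto methyl acetal F9. Aqueous acetic acid in THF would hydrolyse it to the trans keto lactol (3R,4R)-4-(4-benzyloxy-3-methoxybenzoyl)-3-(4-benzyloxy-3-methoxybenzyl)tetrahydrofuran-2-ol F10, and TEMPO with PhI(OAc)2 would oxidise this to 14.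

**Step 10.** The likely failure is over-reduction: hydrogenation of the aryl ketone to the benzylic alcohol and hydrogenolysis of that alcohol once the phenols are free. The fallback sets out from 14 and leads directly to 15. BCl3 with pentamethylbenzene as cation scavenger in CH2Cl2 at −78 °C is a Lewis-acid debenzylation. It involves no hydrogen, leaves the ketone alone and, at that temperature, spares the aryl methyl ethers. No new compound is formed on the way.

## Further compounds

F1 | step 5 | 2-(4-benzyloxy-3-methoxyphenyl)-1,3-dithiane | COc1cc(C2SCCCS2)ccc1OCc1ccccc1
F2 | step 5 | (4-benzyloxy-3-methoxyphenyl)methanol | COc1cc(CO)ccc1OCc1ccccc1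
F3 | step 5 | 4-benzyloxy-3-methoxybenzyl bromide | COc1cc(CBr)ccc1OCc1ccccc1
F4 | step 5 | (3R,4R,5R)-3-(4-benzyloxy-3-methoxybenzyl)-4-[2-(4-benzyloxy-3-methoxyphenyl)-1,3-dithian-2-yl]-5-(l-menthyloxy)dihydrofuran-2(3H)-one | COc1cc(C[C@H]2C(=O)O[C@@H](O[C@@H]3C[C@H](C)CC[C@H]3C(C)C)[C@@H]2C2(SCCCS2)c2ccc(OCc3ccccc3)c(OC)c2)ccc1OCc1ccccc1
F5 | step 5 | (3R,4R)-3-(4-benzyloxy-3-methoxybenzyl)-4-[2-(4-benzyloxy-3-methoxyphenyl)-1,3-dithian-2-yl]dihydrofuran-2(3H)-one | COc1cc(C[C@H]2C(=O)OC[C@@H]2C2(SCCCS2)c2ccc(OCc3ccccc3)c(OC)c2)ccc1OCc1ccccc1
F6 | step 2 | (4-benzyloxy-3-methoxyphenyl)acetaldehyde | O=CCc1ccc(OCc2ccccc2)c(OC)c1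
F7 | step 7 | 3-(4-benzyloxy-3-methoxybenzyl)-1-(4-benzyloxy-3-methoxyphenyl)-4-(hydroxymethyl)cyclobutane-1,2-diol (cis diol, facial mixture) | OC[C@@H]1[C@@H](Cc2ccc(OCc3ccccc3)c(OC)c2)C(O)C1(O)c1ccc(OCc2ccccc2)c(OC)c1
F8 | step 9 | (3R,4S)-4-(4-benzyloxy-3-methoxybenzoyl)-3-(4-benzyloxy-3-methoxybenzyl)-2-methoxytetrahydrofuran (cis; anomeric mixture) | COc1cc(C[C@H]2C(OC)OC[C@H]2C(=O)c2ccc(OCc3ccccc3)c(OC)c2)ccc1OCc1ccccc1
F9 | step 9 | (3R,4R)-4-(4-benzyloxy-3-methoxybenzoyl)-3-(4-benzyloxy-3-methoxybenzyl)-2-methoxytetrahydrofuran (trans; anomeric mixture) | COc1cc(C[C@H]2C(OC)OC[C@@H]2C(=O)c2ccc(OCc3ccccc3)c(OC)c2)ccc1OCc1ccccc1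
F10 | step 9 | (3R,4R)-4-(4-benzyloxy-3-methoxybenzoyl)-3-(4-benzyloxy-3-methoxybenzyl)tetrahydrofuran-2-ol (trans; anomeric mixture) | COc1cc(C[C@H]2C(O)OC[C@@H]2C(=O)c2ccc(OCc3ccccc3)c(OC)c2)ccc1OCc1ccccc1
F0 | step 10 | none | none
A1 | alternative 1 | O-{(2R,3E)-2-[(S)-(4-benzyloxy-3-methoxyphenyl)(tert-butyldimethylsilyloxy)methyl]-4-(4-benzyloxy-3-methoxyphenyl)but-3-en-1-yl} Se-phenyl selenocarbonate | O=C([Se]c1ccccc1)OC[C@@H](/C=C/c1ccc(OCc2ccccc2)c(OC)c1)[C@H](O[Si](C)(C)C(C)(C)C)c1ccc(OCc2ccccc2)c(OC)c1
A2 | alternative 1 | trans-3-(4-benzyloxy-3-methoxybenzyl)-4-[(4-benzyloxy-3-methoxyphenyl)(tert-butyldimethylsilyloxy)methyl]dihydrofuran-2(3H)-one | COc1cc(C[C@H]2C(=O)OC[C@@H]2[C@H](O[Si](C)(C)C(C)(C)C)c2ccc(OCc3ccccc3)c(OC)c2)ccc1OCc1ccccc1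
A3 | alternative 2 | 4-(4-benzyloxy-3-methoxybenzyl)-5-oxo-2,5-dihydrofuran-3-yl trifluoromethanesulfonate | O=C1OCC(OS(=O)(=O)C(F)(F)F)=C1Cc1ccc(OCc2ccccc2)c(OC)c1
A4 | alternative 2 | (4-benzyloxy-3-methoxyphenyl)boronic acid | COc1cc(B(O)O)ccc1OCc1ccccc1
A5 | alternative 2 | carbon monoxide | [C-]#[O+]
A6 | alternative 2 | 3-(4-benzyloxy-3-methoxybenzyl)-4-(4-benzyloxy-3-methoxybenzoyl)furan-2(5H)-one | COc1cc(CC2=C(C(=O)c3ccc(OCc4ccccc4)c(OC)c3)COC2=O)ccc1OCc1ccccc1
A7 | alternative 3 | methyl (E)-4-(4-benzyloxy-3-methoxyphenyl)-4-oxobut-2-enoate | COC(=O)/C=C/C(=O)c1ccc(OCc2ccccc2)c(OC)c1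
A8 | alternative 3 | (4-benzyloxy-3-methoxybenzyl)zinc bromide | COc1cc(C[Zn]Br)ccc1OCc1ccccc1
A9 | alternative 3 | formaldehyde | C=O
A10 | alternative 3 | (3R,4R)-4-(4-benzyloxy-3-methoxybenzoyl)-3-(4-benzyloxy-3-methoxybenzyl)dihydrofuran-2(3H)-one | COc1cc(C[C@H]2C(=O)OC[C@@H]2C(=O)c2ccc(OCc3ccccc3)c(OC)c2)ccc1OCc1ccccc1
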